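**Assumptions:** The target has no stereocentre, so "single enantiomer" is read as the single (2E,6E) geometric isomer. (2E,6E)-Farnesol and methyl 3,4-dihydroxy-5-methoxybenzoate (methyl 3-O-methylgallate) are taken as commercial.

## Retrosynthetic overview

1. Both E-alkenes are bought in (2E,6E)-farnesol (1). The C11–O bond is cut back to the distal alkene, made by site-selective MHAT hydration (1→2).
2. Aryl ether: unprotected diol 2 and unprotected catechol ester 3 are joined by a pKa- and sterics-gated Mitsunobu reaction (→4). One acetylation then caps both remaining OH groups (→5).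
3. Key (bold) disconnection: no phthalide is pre-made. C3–C3a and O2–C1 are cut, so the lactone CH2–O is one formaldehyde stitched on in the last step (5→6). This uses Mg-phenoxide-directed ortho C–H hydroxymethylation intercepted by lactonisation.
4. Ring order: the benzene ring is purchased. The γ-lactone is the only ring formed, and it is formed last.
5. Deliberately avoided: late Williamson coupling of a protected, preformed phthalide catechol with a pre-oxidised C15 allylic bromide.

## Route

**Step 1**
Reactants: 1, (2E,6E)-farnesol
Product: 2, (2E,6E)-3,7,11-trimethyldodeca-2,6-diene-1,11-diol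
Conditions: Mn(dpm)3 (5 mol %), PhSiH3 (1.2 equiv), O2 (1 atm), i-PrOH/CH2Cl2, 0 °C, stop at about 60 % conversion; then P(OEt)3; recover and recycle 1
Reagents that add atoms: dioxygen, O=O (supplies the C11 oxygen; the silane supplies only H)
Why: This is a Mukaiyama–Isayama hydration (metal-hydride H-atom transfer), in which Mn–H puts H• on C10 and O2 traps the tertiary C11 radical faster than it can cyclise onto C6=C7 before the peroxide is reduced; the bulky dpm catalyst favours the least hindered gem-dimethyl terminus, C2=C3 is retarded by the allylic oxygen, partial conversion limits over-hydration, no stereocentre is created, and both purchased E-alkenes are untouched.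

**Step 2**
Reactants: 2, the diol; 3, methyl 3,4-dihydroxy-5-methoxybenzoate (1.3 equiv)
Product: 4, methyl 3-hydroxy-4-{[(2E,6E)-11-hydroxy-3,7,11-trimethyldodeca-2,6-dien-1-yl]oxy}-5-methoxybenzoate
Conditions: PPh3 (1.2 equiv), DIAD (1.2 equiv, slow addition), THF, 0 °C → rt
Reagents that add atoms: none (both partners are listed reactants; PPh3 and DIAD leave no atoms)
Why: In this Mitsunobu etherification only the primary allylic OH forms an alkoxyphosphonium ion (the tertiary OH is inert) and the betaine deprotonates only the most acidic phenol (4-OH, para to CO2Me), so displacement is a clean SN2 at C1 without allylic transposition and the 2E geometry is retained.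

**Step 3**
Reactants: 4
Product: 5, methyl 3-acetoxy-4-{[(2E,6E)-11-acetoxy-3,7,11-trimethyldodeca-2,6-dien-1-yl]oxy}-5-methoxybenzoate
Conditions: Ac2O (5 equiv), Et3N (6 equiv), DMAP (0.5 equiv), CH2Cl2, rt, 24–36 h
Reagents that add atoms: acetic anhydride, CC(=O)OC(C)=O
Why: In this Steglich-type DMAP-catalysed acylation the N-acetylpyridinium ion acetylates the phenol at once and the hindered tertiary alcohol over hours, under basic non-ionising conditions that cause no E1 loss at C11 and no ionisation of the allyl aryl ether.

**Step 4 (key step)**
Reactants: 5
Product: 6, farnesylemefuranone F, 5-{[(2E,6E)-11-acetoxy-3,7,11-trimethyldodeca-2,6-dien-1-yl]oxy}-4-hydroxy-6-methoxyisobenzofuran-1(3H)-one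
Conditions: Mg(OMe)2 (0.6 equiv), MeOH/toluene, rt, 1 h; distil off MeOH/MeOAc; (CH2O)n (5 equiv), toluene, 90 °C, 3 h; then 0 °C, NaBH4 (0.5 equiv), THF/MeOH, 15 min; 10 % aq. citric acid
Reagents that add atoms: paraformaldehyde (reacts as formaldehyde), C=O (supplies C3H2 and ring O2; the ester OMe leaves as MeOH and the aryl acetyl leaves as MeOAc)
Why: Proposed new method: an interrupted Casnati–Skattebøl reaction, in which the near-stoichiometric methoxide on Mg is consumed cleaving only the aryl acetate (far better leaving group, unhindered, while the tertiary acetate is inert), the resulting Mg phenoxide delivers bound CH2O through the usual six-membered chelate to its only free ortho carbon (C2, also para-activated by OMe), and the Mg salicyl alkoxide that a second CH2O would normally oxidise to the aldehyde instead sits ortho to CO2Me and should undergo faster 5-exo-trig lactonisation, with NaBH4 funnelling any 2-formyl ester to the same lactone; the product phenoxide has no free ortho site so the reaction self-terminates, and the closest known reactions are Mg(OMe)2/paraformaldehyde ortho-formylation of phenols and spontaneous phthalide closure of 2-(hydroxymethyl)benzoates.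

## Compound list

| No. | Name | SMILES | Role |
|---|---|---|---|
| 1 | (2E,6E)-farnesol | OC/C=C(\C)CC/C=C(\C)CCC=C(C)C | starting material |
| 2 | (2E,6E)-3,7,11-trimethyldodeca-2,6-diene-1,11-diol | OC/C=C(\C)CC/C=C(\C)CCCC(C)(C)O | intermediate |
| 3 | methyl 3,4-dihydroxy-5-methoxybenzoate | COC(=O)c1cc(O)c(O)c(OC)c1 | starting material |
| 4 | methyl 3-hydroxy-4-{[(2E,6E)-11-hydroxy-3,7,11-trimethyldodeca-2,6-dienyl]oxy}-5-methoxybenzoate | COC(=O)c1cc(O)c(OC/C=C(\C)CC/C=C(\C)CCCC(C)(C)O)c(OC)c1 | intermediate |
| 5 | methyl 3-acetoxy-4-{[(2E,6E)-11-acetoxy-3,7,11-trimethyldodeca-2,6-dienyl]oxy}-5-methoxybenzoate | COC(=O)c1cc(OC(C)=O)c(OC/C=C(\C)CC/C=C(\C)CCCC(C)(C)OC(C)=O)c(OC)c1 | intermediate |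
| 6 | farnesylemefuranone F | COc1cc2c(c(O)c1OC/C=C(\C)CC/C=C(\C)CCCC(C)(C)OC(C)=O)COC2=O | target |

## Step count

Total steps: 4. Longest linear sequence: 4 (1→2→4→5→6).

## Steps most likely to fail

1. **Step 4.**
   - Risk: C2 is flanked by CO2Me and OMg, so attack may be slow. Methoxymethyl-type by-products or partial loss of the tertiary acetate are also possible.
   - Fallback (ring first): annulate the chain-free ester 3 with formaldehyde to give 4,5-dihydroxy-6-methoxyphthalide. Then attach the chain by Mitsunobu at its 5-OH, which is para to the lactone C=O. The chain partner is the 11-acetoxy-1-ol made from 2 by Ac2O/DMAP followed by K2CO3/MeOH, which cleaves only the primary acetate.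

2. **Step 1.**
   - Risk: discrimination of C10=C11 from C6=C7 may be only about 2:1. Expect about 30–40 % yield (about 60 % based on recovered 1), and the 7-ol isomer must be separated.
   - Fallback: replace radical selection by hydrophobic-coiling selection. Treat (2E,6E)-farnesyl acetate with NBS in THF/H2O to form the terminal 10-bromo-11-ol. Hydrodebrominate with (TMS)3SiH/AIBN, then use K2CO3/MeOH to reach 2.

3. **Step 2.**
   - Risk: 3-O-alkylation, bis-alkylation, or sequestration of the catechol as a phosphorane.
   - Fallback (leaving-group-controlled unmasking instead of a free catechol): peracetylate 3 and convert 2 into its C1 allylic bromide (MsCl/Et3N then LiBr, −40 °C). Combine the two with K2CO3/KI in DMF. The 4-acetate, para to the ester, is cleaved first and alkylated in situ. This gives the 3-acetate directly, one tertiary acetylation short of 5.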